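The cyclopentene ring (C1–C2=C3–C4–C5) is cut at C2=C3 and C4–C5. The C6 oxygen, next to the ring fusion, serves as a masked ketone that, with an auxiliary ester, makes C5 a carbanion, while C2 is a formyl group on C1. A Schweizer annulation (Michael addition/intramolecular Wittig) with (E)-prop-1-enyltriphenylphosphonium bromide then delivers C3, C4 and its methyl group and closes the five-membered ring onto the cycloheptane in one operation. The precursor is a monocyclic cycloheptadiene diester from an enantioselective Rh-catalysed [4+3] cycloaddition that sets C1; the remaining centres are relayed from it, except C14 (CBS reduction).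

Key step: step 10

Remarks and assumptions
- Numbering: target numbering throughout. Hydroazulene C1–C10: C1/C5 ring fusion, C2=C3, C4 (Me), C6 (OH), C7 (side chain), C9 (OH), C10 (=CH2). Side chain C11 (Me), C12 (OAc), C13, C14 (OH), C15 (isopropenyl). β is the face of H-5, the C4 methyl, O-6 and the C7 side chain; H-1 and O-9 are α. TBS = tert-butyldimethylsilyl, TES = triethylsilyl.
- Assumption: (E)-3-methylpent-2-en-4-yn-1-ol is bought as the pure E isomer (or distilled from the commercial E/Z mixture).
- Assumption: Rh2(S-PTAD)4 is taken to give the C1 configuration drawn in step 5; if the sense of induction is opposite, Rh2(R-PTAD)4 is used.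

Step 1
Reactants: 1 dimethyl 3-oxopentanedioate; 2 4-acetamidobenzenesulfonyl azide (p-ABSA)
Product: 3 dimethyl 2-diazo-3-oxopentanedioate
Conditions: Et3N, MeCN, 0 °C → rt (1.0 equiv of 2)
Reagents that add atoms: 4-acetamidobenzenesulfonyl azide (2), CC(=O)Nc1ccc(cc1)S(=O)(=O)N=[N+]=[N-]
Why: Regitz diazo transfer to one of the two equivalent active methylene groups; one equivalent of azide should stop at the mono-diazo compound.

Step 2
Reactants: 3 dimethyl 2-diazo-3-oxopentanedioate; 4 tert-butyldimethylsilyl triflate (TBSOTf)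
Product: 5 dimethyl (Z)-3-(tert-butyldimethylsilyloxy)-2-diazopent-3-enedioate
Conditions: Et3N, CH2Cl2, 0 °C
Reagents that add atoms: TBSOTf (4), CC(C)(C)[Si](C)(C)OS(=O)(=O)C(F)(F)F
Why: Soft enolisation and O-silylation of the only remaining enolisable CH2 through the chelated Z enol should give the silyloxy vinyldiazo ester.

Step 3
Reactants: 6 (E)-3-methylpent-2-en-4-yn-1-ol; 7 chlorotriethylsilane
Product: 8 (E)-triethyl[(3-methylpent-2-en-4-yn-1-yl)oxy]silane
Conditions: imidazole, CH2Cl2, 0 °C
Reagents that add atoms: chlorotriethylsilane (7), CC[Si](Cl)(CC)CC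
Why: Standard silylation of a primary alcohol.

Step 4
Reactants: 8 (E)-triethyl[(3-methylpent-2-en-4-yn-1-yl)oxy]silane
Product: 9 (E)-triethyl[(3-methylpenta-2,4-dien-1-yl)oxy]silane
Conditions: H2 (1 atm), Lindlar Pd, quinoline, hexane, rt
Reagents that add atoms: none
Why: Lindlar semihydrogenation should reduce the terminal alkyne to the vinyl group and leave the trisubstituted E alkene untouched.

Step 5
Reactants: 5 silyloxy vinyldiazo diester; 9 dienyl TES ether
Product: 11 cycloheptadiene diester (dimethyl 6-TBSO-10-methyl-1β-[(triethylsilyloxy)methyl]cyclohepta-6,9-diene-5β,7-dicarboxylate; C1 and C5 substituents cis), via cis-divinylcyclopropane 10 (not isolated)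
Conditions: Rh2(S-PTAD)4 (1 mol%), hexanes, −40 °C → rt, slow addition of 5 to 9 (2 equiv); then 50 °C
Reagents that add atoms: vinyldiazo diester (5), COC(=O)/C=C(\O[Si](C)(C)C(C)(C)C)C(=[N+]=[N-])C(=O)OC
Why: Rh(II)-catalysed tandem cyclopropanation/Cope rearrangement ([4+3] cycloaddition of a vinylcarbenoid): the carbenoid should cyclopropanate the monosubstituted C8=C9 vinyl group with the two alkenyl groups cis under catalyst control, and the boat Cope rearrangement joins C5 to C1 and transfers this chirality to C1 through the E diene geometry.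

Step 6
Reactants: 11 cycloheptadiene diester; 12 3-chloroperoxybenzoic acid (mCPBA)
Product: 13 9α,10α-epoxide of 11
Conditions: NaHCO3, CH2Cl2, −20 → 0 °C
Reagents that add atoms: mCPBA (12), OOC(=O)c1cccc(Cl)c1
Why: Prilezhaev epoxidation should take the isolated trisubstituted C9=C10 alkene in preference to the push–pull β-silyloxy acrylate, on the α face anti to the neighbouring β substituent at C1, which sets C9.

Step 7
Reactants: 13 9α,10α-epoxide; 4 TBSOTf
Product: 14 exocyclic allylic silyl ether (dimethyl 6,9α-bis-TBSO-10-methylene-1β-[(triethylsilyloxy)methyl]cyclohept-6-ene-5β,7-dicarboxylate)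
Conditions: TBSOTf, DBU, toluene, −78 → 0 °C
Reagents that add atoms: TBSOTf (4), CC(C)(C)[Si](C)(C)OS(=O)(=O)C(F)(F)F
Why: Silyl triflate/amidine isomerisation of an epoxide to an allylic silyl ether: O-silylation, ionisation at tertiary C10 and loss of a methyl proton should give the C10 methylene while the C9–O bond keeps its configuration.

Step 8
Reactants: 14 exocyclic allylic silyl ether
Product: 15 aldehyde (dimethyl 6,9α-bis-TBSO-1β-formyl-10-methylenecyclohept-6-ene-5β,7-dicarboxylate)
Conditions: (COCl)2, DMSO, CH2Cl2, −78 → −40 °C; then Et3N, −78 → 0 °C; used at once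
Reagents that add atoms: none
Why: Direct Swern oxidation of a primary TES ether: activated DMSO should cleave the primary Et3Si–O bond and oxidise C2 while the secondary TBS ether and the TBS enol ether stay intact.

Step 9
Reactants: 16 allyltriphenylphosphonium bromide
Product: 17 (E)-prop-1-enyltriphenylphosphonium bromide
Conditions: Et3N (cat.), MeCN, reflux
Reagents that add atoms: none
Why: Base-catalysed prototropic shift should move the double bond into conjugation with phosphorus and give the E vinylphosphonium salt.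

Step 10
Reactants: 15 aldehyde; 17 (E)-prop-1-enyltriphenylphosphonium bromide
Product: 20 trans-fused cyclopentene-annulated diester (1α-H; 4β-Me; 5β-CO2Me; C2=C3; C6-OTBS enol ether C6=C7 with C7-CO2Me; 9α-OTBS; 10-methylene), via sodium dienolate 18 (not isolated), via phosphorus ylide 19 (not isolated)
Conditions: NaH (1.0 equiv), THF, 0 °C; then 17, DMF, 0 → 50 °C
Reagents that add atoms: (E)-prop-1-enyltriphenylphosphonium bromide (17), C/C=C/[P+](c1ccccc1)(c1ccccc1)c1ccccc1.[Br-]
Why: NaH should remove the most acidic proton, C5–H, which lies between its ester and the β-silyloxy acrylate (a vinylogous malonate, several pKa units below the C1–H of the aldehyde), and dienolate 18 adds through C5 to C4 of the vinylphosphonium salt; the non-stabilised ylide 19 then attacks the C2 formyl group and the oxaphosphetane collapses with loss of Ph3PO. This is the Schweizer annulation (Michael addition/intramolecular Wittig of a stabilised carbanion that carries a carbonyl group), here with a β-methyl vinylphosphonium salt. The cyclopentene closes by 5-exo-trig addition of the ylide carbon C3 to the aldehyde carbon, and the ring enforces the Z C2=C3 bond. C5 should be attacked on the α face, anti to the C1 formyl group, and the C4 methyl group should take the β position, cis to the C5 ester and away from the bulkier C6 silyloxyalkene; the Michael step is expected to be reversible, so the least strained ring closure should decide C4. The step needs C5 rather than C7 or C1 as the reacting site: addition through C7 cannot reach a five-membered Wittig closure and should revert, and one equivalent of base with freshly made aldehyde limits enolisation at C1.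

Step 11
Reactants: 20 cyclopentene-annulated diester
Product: 22 trans-fused ketone (9α-TBSO-4β-methyl-10-methylene-1αH-5βH-hydroazul-2-en-6-one), via keto diester 21 (not isolated)
Conditions: LiCl, H2O, DMSO, 140 °C
Reagents that add atoms: none
Why: The enol silyl ether should hydrolyse and both β-keto esters undergo Krapcho demethoxycarbonylation; C5 is protonated under equilibrating conditions and should settle as 5β-H, where C6 is trans to both the C4 methyl group and C10 on the cyclopentene.

Step 12
Reactants: 22 trans-fused ketone; 23 ethyl bromoacetate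
Product: 25 γ-keto ester (ethyl 2-(6-oxo-hydroazulen-7β-yl)acetate), via lithium enolate 24 (not isolated)
Conditions: LDA, THF, −78 °C; then 23, DMPU, −78 → −40 °C
Reagents that add atoms: ethyl bromoacetate (23), BrCC(=O)OCC
Why: LDA should form the kinetic enolate at the C7 methylene rather than at the ring-fusion C5–H, and the bromide should enter on the β face, anti to the pseudo-axial 9α-silyloxy group, which sets C7.

Step 13
Reactants: 25 γ-keto ester
Product: 27 cis-fused γ-lactone (O6–C12; 6β-O; 7β-CH2), via hydroxy ester 26 (not isolated)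
Conditions: L-Selectride, THF, −78 °C; then PPTS, PhH, rt
Reagents that add atoms: none
Why: The bulky hydride should add to the α face of the C6 ketone, anti to the C7 side chain and the C4 methyl group, and the resulting 6β-hydroxy ester, cis to the side chain, lactonises.

Step 14
Reactants: 27 cis-fused γ-lactone; 28 iodomethane
Product: 30 α-methyl lactone (11S; methyl cis to H-7), via lactone enolate 29 (not isolated)
Conditions: LDA, THF, −78 °C; then MeI
Reagents that add atoms: iodomethane (28), CI
Why: Alkylation of the lactone enolate should occur on the convex face of the cis-fused bicycle, which places the methyl group cis to H-7 and gives 11S.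

Step 15
Reactants: 30 α-methyl lactone; 31 N,O-dimethylhydroxylamine hydrochloride
Product: 32 6β-hydroxy Weinreb amide
Conditions: i-PrMgCl, THF, −20 → 0 °C
Reagents that add atoms: N,O-dimethylhydroxylamine hydrochloride (31), CNOC.Cl
Why: Weinreb aminolysis of the lactone by the chloromagnesium amide should open the ring without touching C11.

Step 16
Reactants: 32 6β-hydroxy Weinreb amide; 33 triethylsilyl triflate (TESOTf)
Product: 34 6β-OTES Weinreb amide
Conditions: 2,6-lutidine, CH2Cl2, −78 °C
Reagents that add atoms: TESOTf (33), CC[Si](CC)(CC)OS(=O)(=O)C(F)(F)F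
Why: Silyl triflate silylation of the hindered secondary alcohol blocks relactonisation and later acetylation at O-6.

Step 17
Reactants: 34 6β-OTES Weinreb amide
Product: 35 C12 aldehyde
Conditions: DIBAL-H, THF, −78 °C; Rochelle salt work-up; used at once
Reagents that add atoms: none
Why: Reduction of a Weinreb amide should stop at the chelated tetrahedral intermediate and release the α-chiral aldehyde on work-up.

Step 18
Reactants: 36 3-methylbut-3-en-2-one; 37 trimethylsilyl triflate (TMSOTf)
Product: 38 2-(trimethylsilyloxy)-3-methylbuta-1,3-diene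
Conditions: Et3N, Et2O, 0 °C
Reagents that add atoms: TMSOTf (37), C[Si](C)(C)OS(=O)(=O)C(F)(F)F
Why: Soft enolisation of the methyl ketone, whose only enolisable position is the methyl group, should give the silyl enol ether.

Step 19
Reactants: 35 C12 aldehyde; 38 2-(trimethylsilyloxy)-3-methylbuta-1,3-diene
Product: 39 β-hydroxy enone (12S-OH; C14 ketone; isopropenyl)
Conditions: BF3·OEt2, CH2Cl2, −78 °C
Reagents that add atoms: 2-(trimethylsilyloxy)-3-methylbuta-1,3-diene (38), C=C(C)C(=C)O[Si](C)(C)C
Why: Mukaiyama aldol addition through an open transition state should follow Felkin–Anh control from C11 (ring carbon C7 as the large group) and give the 11,12-syn alcohol.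

Step 20
Reactants: 39 β-hydroxy enone; 40 acetic anhydride
Product: 41 12-acetoxy enone
Conditions: pyridine, DMAP (cat.), CH2Cl2, 0 °C
Reagents that add atoms: acetic anhydride (40), CC(=O)OC(C)=O
Why: O-6 and O-9 are silylated, so acylation should take the only free hydroxyl; low temperature limits β-elimination of the acetate.

Step 21
Reactants: 41 12-acetoxy enone
Product: 42 14R allylic alcohol (6-OTES; 9-OTBS; 12-OAc)
Conditions: (S)-Me-CBS (0.5 equiv), catecholborane, toluene, −78 °C
Reagents that add atoms: none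
Why: Corey–Bakshi–Shibata reduction with the isopropenyl group as the large substituent should deliver hydride under catalyst control to give 14R, syn to the C12 acetate, without conjugate reduction or hydroboration.

Step 22
Reactants: 42 bis-silyl ether
Product: 43 CNP0151410.1 (target)
Conditions: HF·pyridine, pyridine, THF, 0 °C → rt
Reagents that add atoms: none
Why: Buffered acidic fluoride should cleave the TES and TBS ethers without hydrolysis or 1,3-migration of the acetate.

Compound list
1 | dimethyl 3-oxopentanedioate | COC(=O)CC(=O)CC(=O)OC | starting material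
2 | 4-acetamidobenzenesulfonyl azide | CC(=O)Nc1ccc(cc1)S(=O)(=O)N=[N+]=[N-] | starting material
3 | dimethyl 2-diazo-3-oxopentanedioate | COC(=O)CC(=O)C(=[N+]=[N-])C(=O)OC | intermediate
4 | tert-butyldimethylsilyl trifluoromethanesulfonate | CC(C)(C)[Si](C)(C)OS(=O)(=O)C(F)(F)F | starting material
5 | dimethyl (Z)-3-(tert-butyldimethylsilyloxy)-2-diazopent-3-enedioate | COC(=O)/C=C(\O[Si](C)(C)C(C)(C)C)C(=[N+]=[N-])C(=O)OC | intermediate
6 | (E)-3-methylpent-2-en-4-yn-1-ol | C#C/C(C)=C/CO | starting material
7 | chlorotriethylsilane | CC[Si](Cl)(CC)CC | starting material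
8 | (E)-triethyl[(3-methylpent-2-en-4-yn-1-yl)oxy]silane | C#C/C(C)=C/CO[Si](CC)(CC)CC | intermediate
9 | (E)-triethyl[(3-methylpenta-2,4-dien-1-yl)oxy]silane | C=C/C(C)=C/CO[Si](CC)(CC)CC | intermediate
10 | cis-divinylcyclopropane: methyl 1-[(Z)-1-(TBSO)-3-methoxy-3-oxoprop-1-enyl]-2-[(E)-4-(triethylsilyloxy)but-2-en-2-yl]cyclopropane-1-carboxylate, alkenyl groups cis | COC(=O)[C@]1(/C(O[Si](C)(C)C(C)(C)C)=C/C(=O)OC)C[C@H]1/C(C)=C/CO[Si](CC)(CC)CC | intermediate (not isolated)
11 | dimethyl 6-TBSO-10-methyl-1β-[(triethylsilyloxy)methyl]cyclohepta-6,9-diene-5β,7-dicarboxylate | CC[Si](CC)(CC)OC[C@H]1C(C)=CCC(C(=O)OC)=C(O[Si](C)(C)C(C)(C)C)[C@H]1C(=O)OC | intermediate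
12 | 3-chloroperoxybenzoic acid | OOC(=O)c1cccc(Cl)c1 | starting material
13 | 9α,10α-epoxide of 11 | CC[Si](CC)(CC)OC[C@H]1[C@]2(C)O[C@@H]2CC(C(=O)OC)=C(O[Si](C)(C)C(C)(C)C)[C@H]1C(=O)OC | intermediate
14 | dimethyl 6,9α-bis-TBSO-10-methylene-1β-[(triethylsilyloxy)methyl]cyclohept-6-ene-5β,7-dicarboxylate | CC[Si](CC)(CC)OC[C@H]1C(=C)[C@H](O[Si](C)(C)C(C)(C)C)CC(C(=O)OC)=C(O[Si](C)(C)C(C)(C)C)[C@H]1C(=O)OC | intermediate
15 | dimethyl 6,9α-bis-TBSO-1β-formyl-10-methylenecyclohept-6-ene-5β,7-dicarboxylate | O=C[C@H]1C(=C)[C@H](O[Si](C)(C)C(C)(C)C)CC(C(=O)OC)=C(O[Si](C)(C)C(C)(C)C)[C@H]1C(=O)OC | intermediate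
16 | allyltriphenylphosphonium bromide | C=CC[P+](c1ccccc1)(c1ccccc1)c1ccccc1.[Br-] | starting material
17 | (E)-prop-1-enyltriphenylphosphonium bromide | C/C=C/[P+](c1ccccc1)(c1ccccc1)c1ccccc1.[Br-] | intermediate
18 | sodium dienolate of 15 (C5 carbanion, drawn as the ester enolate) | [Na+].[O-]C(OC)=C1C(O[Si](C)(C)C(C)(C)C)=C(C(=O)OC)C[C@@H](O[Si](C)(C)C(C)(C)C)C(=C)[C@@H]1C=O | intermediate (not isolated)
19 | phosphorus ylide: C5-alkylated Michael adduct with C4 (β-Me) and C3=PPh3, C1 formyl intact | C=C1[C@H](O[Si](C)(C)C(C)(C)C)CC(C(=O)OC)=C(O[Si](C)(C)C(C)(C)C)[C@](C(=O)OC)([C@@H](C)C=P(c2ccccc2)(c2ccccc2)c2ccccc2)[C@H]1C=O | intermediate (not isolated)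
20 | trans-fused cyclopentene-annulated diester (1α-H, 4β-Me, 5β-CO2Me, C2=C3, 6-OTBS enol ether, 7-CO2Me, 9α-OTBS, 10-methylene) | C=C1[C@H](O[Si](C)(C)C(C)(C)C)CC(C(=O)OC)=C(O[Si](C)(C)C(C)(C)C)[C@]2(C(=O)OC)[C@@H](C)C=C[C@@H]12 | intermediate
21 | keto diester (C6 ketone, 5β- and 7-CO2Me; C7 unassigned) | C=C1[C@H](O[Si](C)(C)C(C)(C)C)CC(C(=O)OC)C(=O)[C@]2(C(=O)OC)[C@@H](C)C=C[C@@H]12 | intermediate (not isolated)
22 | trans-fused ketone: 9α-TBSO-4β-methyl-10-methylene-1αH,5βH-hydroazul-2-en-6-one | C=C1[C@H](O[Si](C)(C)C(C)(C)C)CCC(=O)[C@@H]2[C@@H](C)C=C[C@@H]12 | intermediate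
23 | ethyl bromoacetate | BrCC(=O)OCC | starting material
24 | lithium C6=C7 enolate of 22 | [Li+].[O-]C1=CC[C@@H](O[Si](C)(C)C(C)(C)C)C(=C)[C@@H]2C=C[C@H](C)[C@@H]12 | intermediate (not isolated)
25 | γ-keto ester: ethyl 2-(6-oxo-hydroazulen-7β-yl)acetate | C=C1[C@H](O[Si](C)(C)C(C)(C)C)C[C@@H](CC(=O)OCC)C(=O)[C@@H]2[C@@H](C)C=C[C@@H]12 | intermediate
26 | 6β-hydroxy ester | C=C1[C@H](O[Si](C)(C)C(C)(C)C)C[C@@H](CC(=O)OCC)[C@@H](O)[C@@H]2[C@@H](C)C=C[C@@H]12 | intermediate (not isolated)
27 | cis-fused γ-lactone (O6–C12) | C=C1[C@H](O[Si](C)(C)C(C)(C)C)C[C@H]3CC(=O)O[C@H]3[C@@H]2[C@@H](C)C=C[C@@H]12 | intermediate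
28 | iodomethane | CI | starting material
29 | lithium enolate of lactone 27 | C=C1[C@H](O[Si](C)(C)C(C)(C)C)C[C@H]3C=C([O-])O[C@H]3[C@@H]2[C@@H](C)C=C[C@@H]12.[Li+] | intermediate (not isolated)
30 | α-methyl lactone (11S, methyl cis to H-7) | C=C1[C@H](O[Si](C)(C)C(C)(C)C)C[C@H]3[C@H](C)C(=O)O[C@H]3[C@@H]2[C@@H](C)C=C[C@@H]12 | intermediate
31 | N,O-dimethylhydroxylamine hydrochloride | CNOC.Cl | starting material
32 | 6β-hydroxy Weinreb amide | C=C1[C@H](O[Si](C)(C)C(C)(C)C)C[C@@H]([C@H](C)C(=O)N(C)OC)[C@@H](O)[C@@H]2[C@@H](C)C=C[C@@H]12 | intermediate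
33 | triethylsilyl trifluoromethanesulfonate | CC[Si](CC)(CC)OS(=O)(=O)C(F)(F)F | starting material
34 | 6β-OTES Weinreb amide | C=C1[C@H](O[Si](C)(C)C(C)(C)C)C[C@@H]([C@H](C)C(=O)N(C)OC)[C@@H](O[Si](CC)(CC)CC)[C@@H]2[C@@H](C)C=C[C@@H]12 | intermediate
35 | C12 aldehyde (11S) | C=C1[C@H](O[Si](C)(C)C(C)(C)C)C[C@@H]([C@H](C)C=O)[C@@H](O[Si](CC)(CC)CC)[C@@H]2[C@@H](C)C=C[C@@H]12 | intermediate
36 | 3-methylbut-3-en-2-one | CC(=O)C(C)=C | starting material
37 | trimethylsilyl trifluoromethanesulfonate | C[Si](C)(C)OS(=O)(=O)C(F)(F)F | starting material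
38 | 2-(trimethylsilyloxy)-3-methylbuta-1,3-diene | C=C(C)C(=C)O[Si](C)(C)C | intermediate
39 | β-hydroxy enone (12S-OH, C14 ketone) | C=C1[C@H](O[Si](C)(C)C(C)(C)C)C[C@@H]([C@H](C)[C@@H](O)CC(=O)C(C)=C)[C@@H](O[Si](CC)(CC)CC)[C@@H]2[C@@H](C)C=C[C@@H]12 | intermediate
40 | acetic anhydride | CC(=O)OC(C)=O | starting material
41 | 12-acetoxy enone | C=C1[C@H](O[Si](C)(C)C(C)(C)C)C[C@@H]([C@H](C)[C@@H](OC(C)=O)CC(=O)C(C)=C)[C@@H](O[Si](CC)(CC)CC)[C@@H]2[C@@H](C)C=C[C@@H]12 | intermediate
42 | 14R allylic alcohol, 6-OTES, 9-OTBS, 12-OAc | C=C1[C@H](O[Si](C)(C)C(C)(C)C)C[C@@H]([C@H](C)[C@@H](OC(C)=O)C[C@@H](O)C(C)=C)[C@@H](O[Si](CC)(CC)CC)[C@@H]2[C@@H](C)C=C[C@@H]12 | intermediate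
43 | CNP0151410.1 | C=C(C)[C@H](O)C[C@H](OC(C)=O)[C@@H](C)[C@@H]1C[C@@H](O)C(=C)[C@@H]2C=C[C@H](C)[C@H]2[C@@H]1O | target

Total step count: 22. Longest linear sequence: 18 steps (steps 3–8, 10–17 and 19–22 from (E)-3-methylpent-2-en-4-yn-1-ol; the branch from dimethyl 3-oxopentanedioate through steps 1 and 2 is equally long).

Steps most likely to fail

Step 10. The Michael addition may show poor control of C4 (wrong alkene face or wrong face of C5). The aldehyde may also enolise at C1 before ring closure, which would epimerise C1 or move the C10 methylene into conjugation. Fallback from 15: iridium-catalysed branched-selective allylic alkylation of the C5 carbanion with (E)-but-2-enyl methyl carbonate ([Ir(cod)Cl]2, chiral phosphoramidite, Cs2CO3, THF) sets C4 under ligand control and should give the C5-(but-3-en-2-yl) aldehyde F1. Wittig methylenation of the formyl group (Ph3P=CH2, THF, −78 → 0 °C) gives the diene F2, and ring-closing metathesis (Grubbs II, CH2Cl2, 40 °C) forms C2=C3. The sequence returns to the route at 20.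

Step 12. The kinetic C7 enolate may be alkylated with low facial selectivity, or may equilibrate toward C5 and over-alkylate. Fallback from 22: condensation with (S)-1-amino-2-(methoxymethyl)pyrrolidine (SAMP) gives the SAMP hydrazone F3. Deprotonation at the C7 methylene (LDA, THF, −78 °C) and alkylation with ethyl bromoacetate under auxiliary control should give the alkylated hydrazone F4. Two-phase hydrolysis with aqueous oxalic acid releases the ketone and returns to the route at 25.

Step 7. After ionisation at C10 the cation may undergo a 1,2-hydride shift to the C9 ketone, or lose the C1 proton to give the endocyclic alkene instead of the methylene. Fallback from 13: radical opening of the epoxide at C10 with Cp2TiCl (Cp2TiCl2, Mn, collidine hydrochloride, THF, rt), followed by hydrogen abstraction from the methyl group by a second Ti(III), should give the free exocyclic allylic alcohol F5. Silylation (TBSOTf, 2,6-lutidine, CH2Cl2, −78 °C) returns to the route at 14.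

Further compounds
F1 | step 10 | C5-(but-3-en-2-yl) aldehyde (4β-Me, 5β-CO2Me, C1 formyl) | C=C1[C@H](O[Si](C)(C)C(C)(C)C)CC(C(=O)OC)=C(O[Si](C)(C)C(C)(C)C)[C@](C(=O)OC)([C@@H](C)C=C)[C@H]1C=O
F2 | step 10 | diene for ring-closing metathesis (C1 vinyl, C5 but-3-en-2-yl) | C=C1[C@H](O[Si](C)(C)C(C)(C)C)CC(C(=O)OC)=C(O[Si](C)(C)C(C)(C)C)[C@](C(=O)OC)([C@@H](C)C=C)[C@H]1C=C
F3 | step 12 | SAMP hydrazone of ketone 22 | C=C1[C@H](O[Si](C)(C)C(C)(C)C)CCC(=NN3CCC[C@H]3COC)[C@@H]2[C@@H](C)C=C[C@@H]12
F4 | step 12 | C7β-(ethoxycarbonylmethyl) SAMP hydrazone | C=C1[C@H](O[Si](C)(C)C(C)(C)C)C[C@@H](CC(=O)OCC)C(=NN3CCC[C@H]3COC)[C@@H]2[C@@H](C)C=C[C@@H]12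
F5 | step 7 | free 9α-allylic alcohol with C10 methylene | CC[Si](CC)(CC)OC[C@H]1C(=C)[C@H](O)CC(C(=O)OC)=C(O[Si](C)(C)C(C)(C)C)[C@H]1C(=O)OC
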